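**Plan**

- Numbering per 3-methylquinolizidin-2-one half: ring A = C1, C2 (C=O), C3, C4, N5, C9a; ring B = N5, C6–C9, C9a. The retrosynthesis cuts both C1–CH2(chain) bonds (as C1=CH enones) to give two identical monomers, then in each monomer the chain between its second and third carbon, ring B at C8–C9 and ring A at N5–C4.
- Enabling feature: the run C9–C9a(N5)–C1–C2 is an aspartate backbone (α-carboxyl carbon = C9, β-carboxyl carbon = C2). An acrylate grown from the α-carboxyl carbon on C9a can therefore accept a C8 radical released from an N5-(3-carboxypropyl) arm, which closes ring B.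
- Forward order: ring A by 6-endo aza-Michael closure of a D-aspartate-derived isopropenyl ketone; ring B by decarboxylative radical 6-exo closure; chain by Wittig extension; the 16-membered macrocycle by head-to-tail double Horner–Wadsworth–Emmons dimerization at C1; hydrogenation; equilibration.
- Stereochemistry: C9a from D-aspartate; C3 by thermodynamic control (equatorial methyl); C9 from C9a through the chair-like radical transition state; C1 by the final base equilibration.

Key step: step 9

Assumption: the C1 and C3 configurations of the target are taken to be the thermodynamically preferred ones for a trans-fused quinolizidin-2-one with fixed C9 and C9a (equatorial C3 methyl; axial C1 chain, which avoids the peri clash with the equatorial C9 chain), so base equilibration should converge on the target.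

**Route**

Step 1
Reactants: 1 Boc-D-Asp-OMe (commercial N-Boc α-methyl ester of D-aspartic acid); 2 N,O-dimethylhydroxylamine hydrochloride
Product: 3 methyl (2R)-2-[(tert-butoxycarbonyl)amino]-4-[methoxy(methyl)amino]-4-oxobutanoate
Conditions: EDC·HCl, HOBt (cat.), N-methylmorpholine, CH2Cl2, 0 → 23 °C
Reagents that add atoms: N,O-dimethylhydroxylamine hydrochloride, CNOC.Cl
Why: Carbodiimide/HOBt amide coupling of the free β-carboxyl gives the Weinreb amide without touching the α-ester or the α-stereocentre.

Step 2
Reactants: 3 Weinreb amide; 4 isopropenylmagnesium bromide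
Product: 5 methyl (2R)-2-[(tert-butoxycarbonyl)amino]-5-methyl-4-oxohex-5-enoate
Conditions: 4 (2.5 equiv), THF, −78 → −20 °C; cold 1 M HCl quench
Reagents that add atoms: isopropenylmagnesium bromide, CC(=C)[Mg]Br
Why: Weinreb ketone synthesis, in which the Grignard reagent first removes the carbamate N–H and then adds once to the N-methoxy-N-methylamide as a stable magnesium chelate, while the α-ester beside the magnesiated carbamate is shielded at low temperature.

Step 3
Reactants: 5 Boc-amino isopropenyl ketone
Product: 7 methyl (2R,5R)-5-methyl-4-oxopiperidine-2-carboxylate (2,5-trans), via amino enone trifluoroacetate 6 (not isolated)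
Conditions: CF3CO2H, CH2Cl2, 0 °C; evaporate; i-Pr2NEt, MeOH, 23 °C
Reagents that add atoms: none
Why: Boc acidolysis followed by release of the primary amine allows a 6-endo-trig intramolecular aza-Michael addition to the isopropenyl ketone (N5–C4 bond, ring A), and C3, being α to the ketone, should equilibrate to the equatorial methyl trans to the C9a ester.

Step 4
Reactants: 7 piperidone; 8 ethylene glycol
Product: 9 methyl (6R,9R)-6-methyl-1,4-dioxa-8-azaspiro[4.5]decane-9-carboxylate
Conditions: HC(OEt)3, p-TsOH·H2O (1.2 equiv), CH2Cl2, 23 °C; NaHCO3 work-up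
Reagents that add atoms: ethylene glycol, OCCO
Why: Acid-catalysed ketalization with the amine held as its tosylate and orthoformate as water scavenger runs at room temperature, fixes the C3 configuration and removes the ketone that could open ring A by retro-Michael reaction at C9a.

Step 5
Reactants: 9 ketal amino ester; 10 tert-butyl 4-bromobutanoate
Product: 11 methyl (6R,9R)-8-(4-tert-butoxy-4-oxobutyl)-6-methyl-1,4-dioxa-8-azaspiro[4.5]decane-9-carboxylate
Conditions: K2CO3, NaI (cat.), MeCN, 70 °C
Reagents that add atoms: tert-butyl 4-bromobutanoate, CC(C)(C)OC(=O)CCCBr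
Why: SN2 N-alkylation of the secondary amine by the primary bromide (iodide catalysis) installs the C6–C7–C8 arm with its masked carboxyl and touches no stereocentre.

Step 6
Reactants: 11 N-alkyl amino diester; 12 methyl (triphenylphosphoranylidene)acetate
Product: 14 tert-butyl 4-[(6R,9R)-9-[(E)-3-methoxy-3-oxoprop-1-en-1-yl]-6-methyl-1,4-dioxa-8-azaspiro[4.5]decan-8-yl]butanoate, via α-amino aldehyde 13 (not isolated)
Conditions: i-Bu2AlH (1.2 equiv), CH2Cl2, −78 °C; then 12, −78 → 23 °C
Reagents that add atoms: methyl (triphenylphosphoranylidene)acetate, COC(=O)C=P(c1ccccc1)(c1ccccc1)c1ccccc1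
Why: Partial reduction of the α-amino methyl ester at −78 °C (the tert-butyl ester reacts far more slowly) and in situ Wittig olefination with the stabilized ylide should give the (E)-acrylate without isolating the configurationally labile aldehyde.

Step 7
Reactants: 14 tert-butyl ester acrylate
Product: 15 4-[(6R,9R)-9-[(E)-3-methoxy-3-oxoprop-1-en-1-yl]-6-methyl-1,4-dioxa-8-azaspiro[4.5]decan-8-yl]butanoic acid
Conditions: CF3CO2H, CH2Cl2, 0 → 23 °C; evaporation, pH 7 buffer
Reagents that add atoms: none
Why: Anhydrous acidolysis cleaves the tert-butyl ester through the tert-butyl cation, while the methyl acrylate and the dioxolane (its ionization retarded by the neighbouring ammonium) should survive.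

Step 8
Reactants: 15 amino acid; 16 N-hydroxyphthalimide
Product: 17 1,3-dioxoisoindolin-2-yl 4-[(6R,9R)-9-[(E)-3-methoxy-3-oxoprop-1-en-1-yl]-6-methyl-1,4-dioxa-8-azaspiro[4.5]decan-8-yl]butanoate
Conditions: N,N'-diisopropylcarbodiimide, DMAP (cat.), CH2Cl2, 0 → 23 °C; used at once
Reagents that add atoms: N-hydroxyphthalimide, ON1C(=O)c2ccccc2C1=O
Why: Steglich-type carbodiimide esterification gives the redox-active ester, a class of 4-(dialkylamino)butanoic active ester that is isolable when handled briefly.

Step 9
Reactants: 17 N-hydroxyphthalimide ester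
Product: 18 methyl 2-[(3R,9R,9aR)-2,2-(ethylenedioxy)-3-methyloctahydro-2H-quinolizin-9-yl]acetate
Conditions: Ru(bpy)3(PF6)2 (2 mol %), Hantzsch ester (1.5 equiv), CF3CO2H (1.05 equiv), degassed CH2Cl2 (0.01 M), blue LEDs, 23 °C; NaHCO3 work-up
Reagents that add atoms: none
Why: The photoexcited divalent ruthenium complex is reduced by the Hantzsch ester to monovalent ruthenium, which passes an electron to the phthalimide ester; N–O cleavage and loss of CO2 give the primary C8 radical, which adds to C9 of the acrylate, and the resulting α-ester radical takes a hydrogen atom from the Hantzsch ester. The closest known reaction type is the photoredox reductive decarboxylative conjugate addition (Giese reaction) of N-(acyloxy)phthalimides, run here intramolecularly. Ring B (N5, C6, C7, C8, C9, C9a) closes in the 6-exo-trig mode. The new C9 centre is controlled by C9a through the ring A chair: with the acrylate arm and the N-chain both equatorial, closure should pass through a chair-like transition state with the CH–CO2Me terminus pseudo-equatorial, so that C9–H ends trans to C9a–H. The step needs cyclization to outrun 1,5-hydrogen transfer from C9a–H or C4–H and premature reduction of the radical; this is secured by the electron-poor acceptor, by high dilution and by protonation of N5, which strengthens the adjacent C–H bonds, keeps the amine from quenching the photocatalyst and prevents acyl transfer to nitrogen.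

Step 10
Reactants: 18 quinolizidine ester
Product: 19 2-[(3R,9R,9aR)-2,2-(ethylenedioxy)-3-methyloctahydro-2H-quinolizin-9-yl]ethanol
Conditions: LiAlH4, THF, 0 °C
Reagents that add atoms: none
Why: Hydride reduction of the methyl ester gives the primary alcohol, and the ketal, the tertiary amine and all stereocentres are inert to LiAlH4.

Step 11
Reactants: 19 alcohol
Product: 20 2-[(3R,9R,9aR)-2,2-(ethylenedioxy)-3-methyloctahydro-2H-quinolizin-9-yl]acetaldehyde
Conditions: (COCl)2, DMSO, CH2Cl2, −78 °C; Et3N, −78 → 0 °C
Reagents that add atoms: none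
Why: Swern oxidation stops at the aldehyde and tolerates the tertiary amine and the ketal, and C9, being β to the new carbonyl, cannot epimerize.

Step 12
Reactants: 20 aldehyde; 21 [3-(benzyloxy)propyl]triphenylphosphonium bromide
Product: 22 (3R,9R,9aR)-9-[(Z)-5-(benzyloxy)pent-2-en-1-yl]-2,2-(ethylenedioxy)-3-methyloctahydro-2H-quinolizine
Conditions: 21, KN(SiMe3)2, THF, −78 °C; then 20, −78 → 23 °C
Reagents that add atoms: [3-(benzyloxy)propyl]triphenylphosphonium bromide, [Br-].C(CCOCc1ccccc1)[P+](c1ccccc1)(c1ccccc1)c1ccccc1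
Why: Wittig olefination with the non-stabilized ylide adds the three remaining chain carbons with the terminal oxygen masked as a benzyl ether, and the alkene geometry is irrelevant because the double bond is hydrogenated later.

Step 13
Reactants: 22 ketal benzyl ether
Product: 23 (3R,9R,9aR)-9-[(Z)-5-(benzyloxy)pent-2-en-1-yl]-3-methyloctahydro-2H-quinolizin-2-one
Conditions: 3 M aq. HCl, THF, 60 °C; NaHCO3 work-up
Reagents that add atoms: water, O
Why: Aqueous acid hydrolysis of the dioxolane frees the C2 ketone, the benzyl ether and alkene being acid-stable, and C3 keeps its thermodynamically preferred equatorial methyl.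

Step 14
Reactants: 23 ketone; 24 diethyl chlorophosphate
Product: 27 diethyl [(3R,9R,9aS)-9-[(Z)-5-(benzyloxy)pent-2-en-1-yl]-3-methyl-2-oxooctahydro-2H-quinolizin-1-yl]phosphonate (C1 epimers), via lithium enolate 25 (not isolated), via enol phosphate 26 (not isolated)
Conditions: LiN(i-Pr)2 (1.1 equiv), THF, −78 °C; 24; then LiN(i-Pr)2 (2.2 equiv), −78 → 0 °C; NH4Cl
Reagents that add atoms: diethyl chlorophosphate, CCOP(=O)(Cl)OCC
Why: Kinetic deprotonation at the C1 methylene rather than the C3 methine, O-phosphorylation and base-induced 1,3-shift of phosphorus from oxygen to the vinylic carbon (vinyl phosphate to β-keto phosphonate rearrangement) should place the phosphonate regiospecifically on C1.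

Step 15
Reactants: 27 β-keto phosphonate benzyl ether
Product: 28 diethyl [(3R,9S,9aS)-9-(5-hydroxypentyl)-3-methyl-2-oxooctahydro-2H-quinolizin-1-yl]phosphonate (C1 epimers)
Conditions: H2 (1 atm), Pd(OH)2/C, EtOH, HCl (1.1 equiv), 23 °C
Reagents that add atoms: none
Why: Catalytic hydrogenation saturates the chain alkene and hydrogenolyses the benzyl ether in one operation (the acid prevents amine poisoning of the catalyst), leaving ketone and phosphonate untouched.

Step 16
Reactants: 28 hydroxy phosphonate
Product: 29 diethyl [(3R,9S,9aS)-3-methyl-2-oxo-9-(5-oxopentyl)octahydro-2H-quinolizin-1-yl]phosphonate (C1 epimers)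
Conditions: Dess–Martin periodinane, NaHCO3, CH2Cl2, 0 °C; used at once
Reagents that add atoms: none
Why: Dess–Martin oxidation of the primary alcohol gives the aldehyde without a base strong enough to start olefination of the phosphonate.

Step 17
Reactants: 29 phosphonate aldehyde (two molecules)
Product: 30 macrocyclic (E,E)-bis-enone, 16-membered ring with C1=CH–(CH2)4–C9' and C1'=CH–(CH2)4–C9 links, (3R,9S,9aS) in each half
Conditions: LiCl, DBU, MeCN (0.005 M, slow addition), 23 °C
Reagents that add atoms: none
Why: Horner–Wadsworth–Emmons olefination under Masamune–Roush conditions, run at high dilution as a head-to-tail macrocyclic dimerization (a known double olefination tactic), should form both C1=CH bonds because the phosphonate makes C1 the only nucleophilic site and the mild base avoids aldehyde self-aldol.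

Step 18
Reactants: 30 bis-enone
Product: 31 saturated macrocyclic diketone as a mixture of C1/C1' epimers
Conditions: H2 (1 atm), Pd/C, EtOAc–MeOH, 23 °C
Reagents that add atoms: none
Why: Heterogeneous hydrogenation reduces the two exocyclic trisubstituted enone C=C bonds and creates C1 and C1' without control.

Step 19
Reactants: 31 diketone epimer mixture
Product: 32 target, (1R,3R,9S,9aS) in each of the two identical halves
Conditions: NaOMe (cat.), MeOH, 23 → 50 °C
Reagents that add atoms: none
Why: Reversible enolization equilibrates C1, C1', C3 and C3' (all α to the ketones) to the most stable arrangement, equatorial C3 methyl and axial C1 chain free of the peri clash with the equatorial C9 chain, which is the target, while C9 is not epimerizable and C9a can invert only through reversible retro-Michael opening.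

**Compound list**

1 | Boc-D-Asp-OMe, (3R)-3-[(tert-butoxycarbonyl)amino]-4-methoxy-4-oxobutanoic acid | COC(=O)[C@@H](CC(=O)O)NC(=O)OC(C)(C)C | starting material
2 | N,O-dimethylhydroxylamine hydrochloride | CNOC.Cl | starting material
3 | methyl (2R)-2-[(tert-butoxycarbonyl)amino]-4-[methoxy(methyl)amino]-4-oxobutanoate | COC(=O)[C@@H](CC(=O)N(C)OC)NC(=O)OC(C)(C)C | intermediate
4 | isopropenylmagnesium bromide | CC(=C)[Mg]Br | starting material
5 | methyl (2R)-2-[(tert-butoxycarbonyl)amino]-5-methyl-4-oxohex-5-enoate | COC(=O)[C@@H](CC(=O)C(C)=C)NC(=O)OC(C)(C)C | intermediate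
6 | methyl (2R)-2-amino-5-methyl-4-oxohex-5-enoate trifluoroacetate | COC(=O)[C@@H](CC(=O)C(C)=C)N.OC(=O)C(F)(F)F | intermediate (not isolated)
7 | methyl (2R,5R)-5-methyl-4-oxopiperidine-2-carboxylate | C[C@@H]1CN[C@@H](C(=O)OC)CC1=O | intermediate
8 | ethylene glycol | OCCO | starting material
9 | methyl (6R,9R)-6-methyl-1,4-dioxa-8-azaspiro[4.5]decane-9-carboxylate | C[C@@H]1CN[C@@H](C(=O)OC)CC13OCCO3 | intermediate
10 | tert-butyl 4-bromobutanoate | CC(C)(C)OC(=O)CCCBr | starting material
11 | methyl (6R,9R)-8-(4-tert-butoxy-4-oxobutyl)-6-methyl-1,4-dioxa-8-azaspiro[4.5]decane-9-carboxylate | C[C@@H]1CN(CCCC(=O)OC(C)(C)C)[C@@H](C(=O)OC)CC13OCCO3 | intermediate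
12 | methyl (triphenylphosphoranylidene)acetate | COC(=O)C=P(c1ccccc1)(c1ccccc1)c1ccccc1 | starting material
13 | tert-butyl 4-[(6R,9R)-9-formyl-6-methyl-1,4-dioxa-8-azaspiro[4.5]decan-8-yl]butanoate | C[C@@H]1CN(CCCC(=O)OC(C)(C)C)[C@@H](C=O)CC13OCCO3 | intermediate (not isolated)
14 | tert-butyl 4-[(6R,9R)-9-[(E)-3-methoxy-3-oxoprop-1-en-1-yl]-6-methyl-1,4-dioxa-8-azaspiro[4.5]decan-8-yl]butanoate | C[C@@H]1CN(CCCC(=O)OC(C)(C)C)[C@@H](/C=C/C(=O)OC)CC13OCCO3 | intermediate
15 | 4-[(6R,9R)-9-[(E)-3-methoxy-3-oxoprop-1-en-1-yl]-6-methyl-1,4-dioxa-8-azaspiro[4.5]decan-8-yl]butanoic acid | C[C@@H]1CN(CCCC(=O)O)[C@@H](/C=C/C(=O)OC)CC13OCCO3 | intermediate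
16 | N-hydroxyphthalimide | ON1C(=O)c2ccccc2C1=O | starting material
17 | 1,3-dioxoisoindolin-2-yl 4-[(6R,9R)-9-[(E)-3-methoxy-3-oxoprop-1-en-1-yl]-6-methyl-1,4-dioxa-8-azaspiro[4.5]decan-8-yl]butanoate | C[C@@H]1CN(CCCC(=O)ON2C(=O)c3ccccc3C2=O)[C@@H](/C=C/C(=O)OC)CC13OCCO3 | intermediate
18 | methyl 2-[(3R,9R,9aR)-2,2-(ethylenedioxy)-3-methyloctahydro-2H-quinolizin-9-yl]acetate (C9–H trans to C9a–H) | C[C@@H]1CN2CCC[C@H](CC(=O)OC)[C@H]2CC13OCCO3 | intermediate
19 | 2-[(3R,9R,9aR)-2,2-(ethylenedioxy)-3-methyloctahydro-2H-quinolizin-9-yl]ethanol | C[C@@H]1CN2CCC[C@H](CCO)[C@H]2CC13OCCO3 | intermediate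
20 | 2-[(3R,9R,9aR)-2,2-(ethylenedioxy)-3-methyloctahydro-2H-quinolizin-9-yl]acetaldehyde | C[C@@H]1CN2CCC[C@H](CC=O)[C@H]2CC13OCCO3 | intermediate
21 | [3-(benzyloxy)propyl]triphenylphosphonium bromide | [Br-].C(CCOCc1ccccc1)[P+](c1ccccc1)(c1ccccc1)c1ccccc1 | starting material
22 | (3R,9R,9aR)-9-[(Z)-5-(benzyloxy)pent-2-en-1-yl]-2,2-(ethylenedioxy)-3-methyloctahydro-2H-quinolizine | C[C@@H]1CN2CCC[C@H](C/C=C\CCOCc3ccccc3)[C@H]2CC13OCCO3 | intermediate
23 | (3R,9R,9aR)-9-[(Z)-5-(benzyloxy)pent-2-en-1-yl]-3-methyloctahydro-2H-quinolizin-2-one | C[C@@H]1CN2CCC[C@H](C/C=C\CCOCc3ccccc3)[C@H]2CC1=O | intermediate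
24 | diethyl chlorophosphate | CCOP(=O)(Cl)OCC | starting material
25 | lithium C1=C2 enolate of 23 | C[C@@H]1CN2CCC[C@H](C/C=C\CCOCc3ccccc3)[C@H]2C=C1O[Li] | intermediate (not isolated)
26 | diethyl enol phosphate of 23 (C1=C2, phosphate on the C2 oxygen) | C[C@@H]1CN2CCC[C@H](C/C=C\CCOCc3ccccc3)[C@H]2C=C1OP(=O)(OCC)OCC | intermediate (not isolated)
27 | diethyl [(3R,9R,9aS)-9-[(Z)-5-(benzyloxy)pent-2-en-1-yl]-3-methyl-2-oxooctahydro-2H-quinolizin-1-yl]phosphonate (C1 epimers) | C[C@@H]1CN2CCC[C@H](C/C=C\CCOCc3ccccc3)[C@H]2C(P(=O)(OCC)OCC)C1=O | intermediate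
28 | diethyl [(3R,9S,9aS)-9-(5-hydroxypentyl)-3-methyl-2-oxooctahydro-2H-quinolizin-1-yl]phosphonate (C1 epimers) | C[C@@H]1CN2CCC[C@H](CCCCCO)[C@H]2C(P(=O)(OCC)OCC)C1=O | intermediate
29 | diethyl [(3R,9S,9aS)-3-methyl-2-oxo-9-(5-oxopentyl)octahydro-2H-quinolizin-1-yl]phosphonate (C1 epimers) | C[C@@H]1CN2CCC[C@H](CCCCC=O)[C@H]2C(P(=O)(OCC)OCC)C1=O | intermediate
30 | macrocyclic (E,E)-bis-enone, two (3R,9S,9aS)-3-methylquinolizidin-2-one units joined head to tail by C1=CH–(CH2)4–C9 links | C[C@@H]1CN2CCC[C@@H]3CCCC/C=C4/C(=O)[C@H](C)CN5CCC[C@H](CCCC/C=C(/C1=O)[C@H]32)[C@@H]45 | intermediate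
31 | saturated macrocyclic diketone, C1 and C1' unassigned | C[C@@H]1CN2CCC[C@@H]3CCCCCC4C(=O)[C@H](C)CN5CCC[C@H](CCCCCC(C1=O)[C@H]32)[C@@H]45 | intermediate
32 | target, C2-symmetric bis(3-methylquinolizidin-2-one) macrocycle, (1R,3R,9S,9aS) in each half | C[C@@H]1CN2CCC[C@@H]3CCCCC[C@H]4C(=O)[C@H](C)CN5CCC[C@H](CCCCC[C@@H](C1=O)[C@H]32)[C@@H]45 | target

**Step count and risks**

Total step count: 19. Longest linear sequence: 19 steps from 1 (step 17 joins two molecules of the same intermediate).

Step 9. The C8 radical may abstract hydrogen from C9a or C4 by 1,5-transfer, or be reduced before it closes, and the closure may show poor facial selectivity at C9. Fallback: ring B would be closed by an anionic route instead. Setting out from 9, N-alkylation with 3-bromopropyl phenyl sulfone (K2CO3, NaI, MeCN) gives the sulfone amino ester F1. Reduction with i-Bu2AlH and in situ olefination with 12, as in step 6, give the sulfone acrylate F2. Deprotonation next to sulfur (KN(SiMe3)2, THF, −78 °C) should trigger a 6-exo-trig intramolecular Michael addition through the same chair-like arrangement to the quinolizidine sulfone F3. Reductive desulfonylation (Na/Hg amalgam, Na2HPO4, MeOH, −20 °C) would then return the route at 18.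

Step 17. Linear oligomerization, closure of one monomer onto its own chain, sluggish olefination of the hindered cyclic phosphonate, or base-induced migration of the new double bond into ring A towards N5 may erode the dimerization. Fallback: the two olefinations would be done one at a time. Slow addition of 29 to an excess of 28 under the same LiCl/DBU conditions gives the linear hydroxy enone phosphonate F4. Dess–Martin oxidation gives the linear aldehyde F5, in which only one phosphonate and one aldehyde remain. A unimolecular Horner–Wadsworth–Emmons macrocyclization at high dilution would then return the route at 30.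

Step 14. Proton removal on the C3 side, an incomplete oxygen-to-carbon phosphorus shift, or β-elimination of N5 from the C1 carbanion would give regioisomeric or ring-opened material. Fallback: the phosphonate would be abandoned. Setting out from 22, hydrogenation and hydrogenolysis (H2, Pd(OH)2/C, EtOH, HCl) give the saturated ketal alcohol F6. Dess–Martin oxidation gives the ketal aldehyde F7, and aqueous HCl gives the keto aldehyde F8. A base-mediated aldol condensation at high dilution (Ba(OH)2, MeOH) would then dimerize F8 head to tail. Only the C1 aldol can dehydrate to a conjugated enone, so the C3 adducts revert, and the route is rejoined at 30. Aldehyde self-condensation competes, which is why this is the second choice.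

**Further compounds**

F1 | step 9 | methyl (6R,9R)-6-methyl-8-[3-(phenylsulfonyl)propyl]-1,4-dioxa-8-azaspiro[4.5]decane-9-carboxylate | C[C@@H]1CN(CCCS(=O)(=O)c2ccccc2)[C@@H](C(=O)OC)CC13OCCO3
F2 | step 9 | methyl (E)-3-[(6R,9R)-6-methyl-8-[3-(phenylsulfonyl)propyl]-1,4-dioxa-8-azaspiro[4.5]decan-9-yl]acrylate | C[C@@H]1CN(CCCS(=O)(=O)c2ccccc2)[C@@H](/C=C/C(=O)OC)CC13OCCO3
F3 | step 9 | 8-(phenylsulfonyl) derivative of 18 (C8 epimers; C3, C9, C9a as in 18) | C[C@@H]1CN2CCC(S(=O)(=O)c3ccccc3)[C@H](CC(=O)OC)[C@H]2CC13OCCO3
F4 | step 17 | linear dimer: 1-alkylidene quinolizidinone carrying a 9-(5-hydroxypentyl) chain, linked through C1=CH–(CH2)4 to C9 of a second unit that keeps its C1 phosphonate | C[C@@H]1CN2CCC[C@H](CCCCCO)[C@H]2/C(C1=O)=C\CCCC[C@H]3CCCN4C[C@@H](C)C(=O)C(P(=O)(OCC)OCC)[C@H]34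
F5 | step 17 | linear dimer aldehyde, as F4 with a 9-(5-oxopentyl) chain | C[C@@H]1CN2CCC[C@H](CCCCC=O)[C@H]2/C(C1=O)=C\CCCC[C@H]3CCCN4C[C@@H](C)C(=O)C(P(=O)(OCC)OCC)[C@H]34
F6 | step 14 | 5-[(3R,9S,9aR)-2,2-(ethylenedioxy)-3-methyloctahydro-2H-quinolizin-9-yl]pentan-1-ol | C[C@@H]1CN2CCC[C@H](CCCCCO)[C@H]2CC13OCCO3
F7 | step 14 | 5-[(3R,9S,9aR)-2,2-(ethylenedioxy)-3-methyloctahydro-2H-quinolizin-9-yl]pentanal | C[C@@H]1CN2CCC[C@H](CCCCC=O)[C@H]2CC13OCCO3
F8 | step 14 | 5-[(3R,9S,9aR)-3-methyl-2-oxooctahydro-2H-quinolizin-9-yl]pentanal | C[C@@H]1CN2CCC[C@H](CCCCC=O)[C@H]2CC1=O
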